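**Retrosynthetic overview**
1. The target is reached by global hydrogenolysis of its nonabenzyl ether, which comes from Tamao–Fleming oxidation (retention) of a 3-silylflavan; the C3–Si bond is the masked C3–OH.
2. The flavan dihydropyran ring is disconnected at O1–C2 and C3–C4: an enantioselective, stereoconvergent oxa-[4+2] between an o-quinone methide (from a racemic o-hydroxybenzhydrol) and a (Z)-β-silylstyrene closes this ring and sets C2, C3 and C4 in one operation.
3. Enabling feature: in the flavan unit O1 sits on C8a ortho to C4a and the C7 oxygen is para to C4a, so the doubly benzylic C4 (bonded to flavonol C5) is a latent o-quinone methide carbon (O1=C8a–C4a=C4); C2 is benzylic to the 3,4-dioxygenated B ring, which takes up the developing charge.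
4. The benzhydrol comes from ortho-hydroxyalkylation of 2,3-bis(benzyloxy)phenol with a flavonol-5-carbaldehyde, itself made by C4=O-directed C5–H olefination and oxidative cleavage of pentabenzyl 3,7,8,3',4'-pentahydroxyflavone (Algar–Flynn–Oyamada route from gallacetophenone).
5. Ring order: all benzene rings are bought; the flavonol pyranone ring is closed first (step 3), the flavan dihydropyran ring last (step 11).

Key step: step 11

Remark (assumption): the sense of induction of the chiral acid in step 11 cannot be derived from first principles; the catalyst antipode is taken to be the one that delivers (4S), to be confirmed on the first run.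

**Step 1**
Reactants: 1 gallacetophenone [1-(2,3,4-trihydroxyphenyl)ethanone]
Product: 2 1-[3,4-bis(benzyloxy)-2-hydroxyphenyl]ethanone
Conditions: BnBr (2.1 equiv), K2CO3 (2.1 equiv), DMF, rt
Reagents that add atoms: benzyl bromide, BrCc1ccccc1
Why: Williamson etherification in which the 2-OH, held in a strong hydrogen bond to the acetyl carbonyl, is the least nucleophilic hydroxyl, so two equivalents of benzyl bromide should cap the 3- and 4-OH selectively.

**Step 2**
Reactants: 2 1-[3,4-bis(benzyloxy)-2-hydroxyphenyl]ethanone; 3 3,4-bis(benzyloxy)benzaldehyde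
Product: 4 (E)-1-[3,4-bis(benzyloxy)-2-hydroxyphenyl]-3-[3,4-bis(benzyloxy)phenyl]prop-2-en-1-one
Conditions: KOH (aq. 50%), EtOH/THF, rt
Reagents that add atoms: none
Why: Claisen–Schmidt aldol condensation of the methyl ketone enolate with a non-enolisable aldehyde, with E1cB dehydration giving the (E)-enone.

**Step 3**
Reactants: 4 (E)-2'-hydroxychalcone
Product: 6 7,8-bis(benzyloxy)-2-[3,4-bis(benzyloxy)phenyl]-3-hydroxy-4H-chromen-4-one, via trans-dihydroflavonol 5 (not isolated)
Conditions: 30% H2O2, NaOH (aq.), MeOH/THF, 0 °C → rt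
Reagents that add atoms: hydrogen peroxide, OO
Why: Algar–Flynn–Oyamada oxidative cyclisation, in which the phenoxide closes onto the enone β-carbon while the α-carbon is hydroxylated and the dihydroflavonol is dehydrogenated in the same flask; the absence of a 6'-substituent favours flavonol over aurone.

**Step 4**
Reactants: 6 3-hydroxyflavone
Product: 7 3,7,8-tris(benzyloxy)-2-[3,4-bis(benzyloxy)phenyl]-4H-chromen-4-one
Conditions: BnBr, K2CO3, DMF, 60 °C
Reagents that add atoms: benzyl bromide, BrCc1ccccc1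
Why: Williamson O-alkylation of the acidic 3-enol caps the last free hydroxyl and leaves the C4 carbonyl free to act as a directing group.

**Step 5**
Reactants: 7 pentabenzyl flavonol
Product: 8 3,7,8-tris(benzyloxy)-2-[3,4-bis(benzyloxy)phenyl]-5-[(E)-2-phenylethenyl]-4H-chromen-4-one
Conditions: [Cp*RhCl2]2 (2.5 mol %), AgSbF6 (10 mol %), Cu(OAc)2 (2.1 equiv), styrene (2 equiv), DCE, 110 °C
Reagents that add atoms: styrene, C=Cc1ccccc1
Why: Rh(III)-catalysed carbonyl-directed C–H olefination (oxidative Heck type), in which the chromone C4=O forms a five-membered rhodacycle at the peri C5–H, the only C–H it can reach, and styrene insertion/β-hydride elimination gives the (E)-alkene with Cu(II) as reoxidant.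

**Step 6**
Reactants: 8 5-styrylflavonol pentabenzyl ether
Product: 10 3,7,8-tris(benzyloxy)-2-[3,4-bis(benzyloxy)phenyl]-4-oxo-4H-chromene-5-carbaldehyde, via threo-diol 9 (not isolated)
Conditions: OsO4 (2 mol %), NaIO4 (4 equiv), 2,6-lutidine, dioxane/H2O, rt
Reagents that add atoms: sodium periodate (terminal oxygen source), [Na+].[O-]I(=O)(=O)=O; osmium tetroxide (catalytic oxygen carrier), O=[Os](=O)(=O)=O
Why: Lemieux–Johnson oxidation, in which the disubstituted stilbene-type alkene should be dihydroxylated much faster than the tetrasubstituted, carbonyl-conjugated C2=C3 bond of the chromone, and periodate cleaves the glycol to the aldehyde.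

**Step 7**
Reactants: 11 2,3-bis(benzyloxy)benzaldehyde
Product: 13 2,3-bis(benzyloxy)phenol, via aryl formate 12 (not isolated)
Conditions: mCPBA, CH2Cl2, 0 °C → rt; then KOH, MeOH/H2O, rt; acidic work-up
Reagents that add atoms: 3-chloroperbenzoic acid, O=C(OO)c1cccc(Cl)c1
Why: Dakin-type Baeyer–Villiger oxidation, in which the electron-rich aryl group migrates in the Criegee intermediate to give the aryl formate, which is saponified in the same flask.

**Step 8**
Reactants: 10 flavonol-5-carbaldehyde; 13 2,3-bis(benzyloxy)phenol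
Product: 14 rac-3,7,8-tris(benzyloxy)-5-{[3,4-bis(benzyloxy)-2-hydroxyphenyl](hydroxy)methyl}-2-[3,4-bis(benzyloxy)phenyl]-4H-chromen-4-one
Conditions: 13 + EtMgBr (1.0 equiv), Et2O, 0 °C; solvent exchange to CH2Cl2; then 10, rt; aq. NH4Cl
Reagents that add atoms: none
Why: ortho-specific hydroxyalkylation of a bromomagnesium phenoxide, which binds the aldehyde and delivers it through a six-membered chelate to the only free ortho position (also para to the 3-benzyloxy group); the carbinol forms as a racemate, which is harmless because this centre is erased in step 11.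

**Step 9**
Reactants: 3 3,4-bis(benzyloxy)benzaldehyde
Product: 15 1,2-bis(benzyloxy)-4-ethynylbenzene
Conditions: dimethyl (1-diazo-2-oxopropyl)phosphonate, K2CO3, MeOH, rt
Reagents that add atoms: dimethyl (1-diazo-2-oxopropyl)phosphonate (Ohira–Bestmann reagent), COP(=O)(OC)C(=[N+]=[N-])C(C)=O
Why: Seyferth–Gilbert homologation, in which the diazomethylphosphonate anion released by methanolysis olefinates the aldehyde and the diazoalkene loses N2 with a 1,2-hydrogen shift.

**Step 10**
Reactants: 15 aryl alkyne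
Product: 16 benzyl{(Z)-2-[3,4-bis(benzyloxy)phenyl]ethenyl}dimethylsilane
Conditions: BnMe2SiH (1.2 equiv), [RuCl2(p-cymene)]2 (2.5 mol %), CH2Cl2, 40 °C
Reagents that add atoms: benzyl(dimethyl)silane, C[SiH](C)Cc1ccccc1
Why: Ru(II)-catalysed trans-hydrosilylation of a terminal aryl alkyne adds H and Si anti across the triple bond to give the β-(Z)-vinylsilane, whose geometry later encodes the 2,3-cis relationship.

**Step 11**
Reactants: 14 racemic o-hydroxybenzhydrol; 16 (Z)-β-silylstyrene (1.5 equiv)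
Product: 18 3,7,8-tris(benzyloxy)-5-{(2R,3R,4S)-3-[benzyl(dimethyl)silyl]-7,8-bis(benzyloxy)-2-[3,4-bis(benzyloxy)phenyl]-3,4-dihydro-2H-chromen-4-yl}-2-[3,4-bis(benzyloxy)phenyl]-4H-chromen-4-one, via (E)-o-quinone methide 17 (not isolated)
Conditions: (R)-TRIP N-triflylphosphoramide (10 mol %; antipode per remark), 5 Å MS, toluene, −20 → 0 °C
Reagents that add atoms: none
Why: Proposed new method: the chiral acid dehydrates either enantiomer of 14 to the same planar (E)-o-quinone methide 17, which stays hydrogen-bonded to the chiral anion and undergoes an asynchronous inverse-electron-demand oxa-[4+2] with 16 in which the silicon-bearing carbon bonds to C4 first while charge builds at C2, stabilised by the 3,4-dioxygenated aryl group and by the β-C–Si bond, before O1 closes anti to silicon. The closest known reaction type is the chiral Brønsted-acid-catalysed [4+2] cycloaddition of in situ generated o-quinone methides with styrenes, combined with silyl-retentive annulations of vinyl- and allylsilanes with cationic electrophiles; a (Z)-β-silylstyrene as the 2π partner has not been shown. The dihydropyran ring is closed in a [4+2] mode (C3–C4 and O1–C2 bonds), in the stepwise limit by six-membered capture of the β-silyl benzylic cation by the phenolic oxygen. C2/C3 cis follows from the (Z)-alkene geometry transmitted suprafacially (the β-silicon effect blocks rotation about C2–C3), C3/C4 trans from an exo approach in which SiMe2Bn and the aryl group of 16 point away from the quinone methide ring and the peri-substituted flavonyl group, and the absolute configuration (4S, hence 2R,3R) from the chiral counter-anion shielding one face of C4, so that the step is stereoconvergent with respect to 14. The selectivities needed are C–C bonding at the silyl carbon (secured by the matched α-silyl/benzylic polarisation of 16), annulation over desilylative vinylation (secured by intramolecular capture in a non-nucleophilic medium) and exo over endo (secured by the bulk of silicon next to C4).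

**Step 12**
Reactants: 18 3-silylflavan
Product: 20 3,7,8-tris(benzyloxy)-5-{(2R,3R,4S)-7,8-bis(benzyloxy)-2-[3,4-bis(benzyloxy)phenyl]-3-hydroxy-3,4-dihydro-2H-chromen-4-yl}-2-[3,4-bis(benzyloxy)phenyl]-4H-chromen-4-one, via fluorosilane 19 (not isolated)
Conditions: TBAF, THF, 0 °C; then KHCO3, 30% H2O2, MeOH, rt
Reagents that add atoms: hydrogen peroxide, OO
Why: Tamao–Fleming oxidation of a benzyldimethylsilyl group, in which fluoride cleaves the Si–benzyl bond, hydroperoxide adds to silicon and C3 migrates to oxygen with retention, so the 2,3-cis-3,4-trans arrangement is carried over; in the conformer with equatorial C2-aryl the axial C–Si bond is gauche to C2–O1, which should disfavour Peterson-type ring opening.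

**Step 13**
Reactants: 20 nonabenzyl ether
Product: 21 2-(3,4-dihydroxyphenyl)-5-[(2R,3R,4S)-2-(3,4-dihydroxyphenyl)-3,7,8-trihydroxy-3,4-dihydro-2H-chromen-4-yl]-3,7,8-trihydroxy-4H-chromen-4-one
Conditions: H2 (1 atm), 20% Pd(OH)2/C, THF/MeOH, rt
Reagents that add atoms: none
Why: hydrogenolysis of nine benzyl ethers over Pearlman's catalyst under neutral conditions should leave the chromone enone, the C2–O1 benzylic ether and all three stereocentres untouched.

**Compound list**
1 | gallacetophenone, 1-(2,3,4-trihydroxyphenyl)ethanone | CC(=O)c1ccc(O)c(O)c1O | starting material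
2 | 1-[3,4-bis(benzyloxy)-2-hydroxyphenyl]ethanone | CC(=O)c1ccc(OCc2ccccc2)c(OCc2ccccc2)c1O | intermediate
3 | 3,4-bis(benzyloxy)benzaldehyde | O=Cc1ccc(OCc2ccccc2)c(OCc2ccccc2)c1 | starting material
4 | (E)-1-[3,4-bis(benzyloxy)-2-hydroxyphenyl]-3-[3,4-bis(benzyloxy)phenyl]prop-2-en-1-one | O=C(/C=C/c1ccc(OCc2ccccc2)c(OCc2ccccc2)c1)c1ccc(OCc2ccccc2)c(OCc2ccccc2)c1O | intermediate
5 | trans-7,8-bis(benzyloxy)-2-[3,4-bis(benzyloxy)phenyl]-3-hydroxychroman-4-one (racemic, one enantiomer drawn; formed in situ in step 3) | O=C1c2ccc(OCc3ccccc3)c(OCc3ccccc3)c2O[C@H](c2ccc(OCc3ccccc3)c(OCc3ccccc3)c2)[C@H]1O | intermediate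
6 | 7,8-bis(benzyloxy)-2-[3,4-bis(benzyloxy)phenyl]-3-hydroxy-4H-chromen-4-one | O=c1c(O)c(-c2ccc(OCc3ccccc3)c(OCc3ccccc3)c2)oc2c(OCc3ccccc3)c(OCc3ccccc3)ccc12 | intermediate
7 | 3,7,8-tris(benzyloxy)-2-[3,4-bis(benzyloxy)phenyl]-4H-chromen-4-one | O=c1c(OCc2ccccc2)c(-c2ccc(OCc3ccccc3)c(OCc3ccccc3)c2)oc2c(OCc3ccccc3)c(OCc3ccccc3)ccc12 | intermediate
8 | 3,7,8-tris(benzyloxy)-2-[3,4-bis(benzyloxy)phenyl]-5-[(E)-2-phenylethenyl]-4H-chromen-4-one | O=c1c(OCc2ccccc2)c(-c2ccc(OCc3ccccc3)c(OCc3ccccc3)c2)oc2c(OCc3ccccc3)c(OCc3ccccc3)cc(/C=C/c3ccccc3)c12 | intermediate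
9 | threo-5-(1,2-dihydroxy-2-phenylethyl) derivative of 7 (racemic, one enantiomer drawn; formed in situ in step 6) | O=c1c(OCc2ccccc2)c(-c2ccc(OCc3ccccc3)c(OCc3ccccc3)c2)oc2c(OCc3ccccc3)c(OCc3ccccc3)cc([C@@H](O)[C@H](O)c3ccccc3)c12 | intermediate
10 | 3,7,8-tris(benzyloxy)-2-[3,4-bis(benzyloxy)phenyl]-4-oxo-4H-chromene-5-carbaldehyde | O=c1c(OCc2ccccc2)c(-c2ccc(OCc3ccccc3)c(OCc3ccccc3)c2)oc2c(OCc3ccccc3)c(OCc3ccccc3)cc(C=O)c12 | intermediate
11 | 2,3-bis(benzyloxy)benzaldehyde | O=Cc1cccc(OCc2ccccc2)c1OCc1ccccc1 | starting material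
12 | 2,3-bis(benzyloxy)phenyl formate (formed in situ in step 7) | O=COc1cccc(OCc2ccccc2)c1OCc1ccccc1 | intermediate
13 | 2,3-bis(benzyloxy)phenol | Oc1cccc(OCc2ccccc2)c1OCc1ccccc1 | intermediate
14 | rac-3,7,8-tris(benzyloxy)-5-{[3,4-bis(benzyloxy)-2-hydroxyphenyl](hydroxy)methyl}-2-[3,4-bis(benzyloxy)phenyl]-4H-chromen-4-one | O=c1c(OCc2ccccc2)c(-c2ccc(OCc3ccccc3)c(OCc3ccccc3)c2)oc2c(OCc3ccccc3)c(OCc3ccccc3)cc(C(O)c3ccc(OCc4ccccc4)c(OCc4ccccc4)c3O)c12 | intermediate
15 | 1,2-bis(benzyloxy)-4-ethynylbenzene | C#Cc1ccc(OCc2ccccc2)c(OCc2ccccc2)c1 | intermediate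
16 | benzyl{(Z)-2-[3,4-bis(benzyloxy)phenyl]ethenyl}dimethylsilane | C[Si](C)(Cc1ccccc1)/C=C\c1ccc(OCc2ccccc2)c(OCc2ccccc2)c1 | intermediate
17 | (E)-o-quinone methide, 5-{(E)-[3,4-bis(benzyloxy)-2-oxocyclohexa-3,5-dien-1-ylidene]methyl} derivative of 7 (formed in situ in step 11) | O=c1c(OCc2ccccc2)c(-c2ccc(OCc3ccccc3)c(OCc3ccccc3)c2)oc2c(OCc3ccccc3)c(OCc3ccccc3)cc(/C=C3\C=CC(OCc4ccccc4)=C(OCc4ccccc4)C3=O)c12 | intermediate
18 | 3,7,8-tris(benzyloxy)-5-{(2R,3R,4S)-3-[benzyl(dimethyl)silyl]-7,8-bis(benzyloxy)-2-[3,4-bis(benzyloxy)phenyl]-3,4-dihydro-2H-chromen-4-yl}-2-[3,4-bis(benzyloxy)phenyl]-4H-chromen-4-one (2,3-cis, 3,4-trans) | O=c1c(OCc2ccccc2)c(-c2ccc(OCc3ccccc3)c(OCc3ccccc3)c2)oc2c(OCc3ccccc3)c(OCc3ccccc3)cc([C@H]3c4ccc(OCc5ccccc5)c(OCc5ccccc5)c4O[C@H](c4ccc(OCc5ccccc5)c(OCc5ccccc5)c4)[C@@H]3[Si](C)(C)Cc3ccccc3)c12 | intermediate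
19 | (2R,3R,4S)-3-[fluoro(dimethyl)silyl] analogue of 18 (formed in situ in step 12) | O=c1c(OCc2ccccc2)c(-c2ccc(OCc3ccccc3)c(OCc3ccccc3)c2)oc2c(OCc3ccccc3)c(OCc3ccccc3)cc([C@H]3c4ccc(OCc5ccccc5)c(OCc5ccccc5)c4O[C@H](c4ccc(OCc5ccccc5)c(OCc5ccccc5)c4)[C@@H]3[Si](C)(C)F)c12 | intermediate
20 | 3,7,8-tris(benzyloxy)-5-{(2R,3R,4S)-7,8-bis(benzyloxy)-2-[3,4-bis(benzyloxy)phenyl]-3-hydroxy-3,4-dihydro-2H-chromen-4-yl}-2-[3,4-bis(benzyloxy)phenyl]-4H-chromen-4-one | O=c1c(OCc2ccccc2)c(-c2ccc(OCc3ccccc3)c(OCc3ccccc3)c2)oc2c(OCc3ccccc3)c(OCc3ccccc3)cc([C@H]3c4ccc(OCc5ccccc5)c(OCc5ccccc5)c4O[C@H](c4ccc(OCc5ccccc5)c(OCc5ccccc5)c4)[C@@H]3O)c12 | intermediate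
21 | 2-(3,4-dihydroxyphenyl)-5-[(2R,3R,4S)-2-(3,4-dihydroxyphenyl)-3,7,8-trihydroxy-3,4-dihydro-2H-chromen-4-yl]-3,7,8-trihydroxy-4H-chromen-4-one | O=c1c(O)c(-c2ccc(O)c(O)c2)oc2c(O)c(O)cc([C@H]3c4ccc(O)c(O)c4O[C@H](c4ccc(O)c(O)c4)[C@@H]3O)c12 | target

**Step count**
Total steps: 13. Longest linear sequence: 10 (steps 1–6, 8, 11, 12, 13).

**Steps most likely to fail**

Step 11 (Proposed new method). What may go wrong: loss of silicon from the β-silyl cation (vinylation instead of ring closure), endo approach leading to the 3,4-cis isomer, acid-induced protodesilylation or Z→E drift of the vinylsilane, reversible capture of the quinone methide by the peri pyranone oxygen, or weak facial discrimination by the chiral anion.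

Fallback with known chemistry, setting out from 14 and returning at 21:
- 14 and benzyloxyacetaldehyde are combined under amine catalysis ((S)-diphenylprolinol trimethylsilyl ether with an acid co-catalyst that releases the quinone methide). This enamine/o-quinone methide formal [4+2] should give the 3,4-trans lactol 3,7,8-tris(benzyloxy)-5-[(3R,4S)-3,7,8-tris(benzyloxy)-2-hydroxy-3,4-dihydro-2H-chromen-4-yl]-2-[3,4-bis(benzyloxy)phenyl]-4H-chromen-4-one F1 as an anomer mixture.
- Addition of [3,4-bis(benzyloxy)phenyl]magnesium bromide F2 (from commercial 4-bromo-1,2-bis(benzyloxy)benzene and Mg) to the open aldehyde form gives the (2R,3S)-2-(benzyloxy)-1-[3,4-bis(benzyloxy)phenyl]-3-[3,4-bis(benzyloxy)-2-hydroxyphenyl]-3-(flavon-5-yl)propan-1-ol F3 (C1 epimers).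
- MnO2 in CH2Cl2 oxidises the benzylic carbinol to the corresponding aryl ketone F4.
- Reductive etherification (Et3SiH, TMSOTf, CH2Cl2, −78 °C) closes the pyran ring through the cyclic oxocarbenium ion, with hydride delivered anti to the pseudo-axial 3-benzyloxy group, to give the 2,3-cis (2R,3R,4S) decabenzyl ether F5.
- Hydrogenolysis under the conditions of step 13 then gives 21.

Step 12. What may go wrong: after fluoride activation, anti-elimination of the silicate with the C2 aryloxide (ring opening to a 1,3-diarylpropene) or protodesilylation may compete with migration of C3 to oxygen.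

Fallback, setting out from 15 and 14 and returning at 20: silicon is replaced by boron. Rh(I)/P(iPr)3-catalysed trans-hydroboration of 15 with pinacolborane gives 2-{(Z)-2-[3,4-bis(benzyloxy)phenyl]ethenyl}-4,4,5,5-tetramethyl-1,3,2-dioxaborolane F6. The cycloaddition of step 11 run with F6 in place of 16 should give the 3-boryl flavan (2S,3R,4S by CIP, same spatial arrangement as 18) F7. Oxidation with NaBO3·4H2O in THF/H2O at rt, without fluoride, replaces boron by hydroxyl with retention and gives 20. This fallback depends on the step-11 cycloaddition accepting an alkenylboronate.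

Step 8. What may go wrong: slow addition at the peri-hindered aldehyde, and premature ionisation of the product to the quinone methide under the Lewis-acidic magnesium conditions, leading to a second arylation.

Fallback, setting out from 10 and 13 and returning at 14: a boron template replaces magnesium. Heating 13, 10 and phenylboronic acid with catalytic propionic acid in toluene with azeotropic removal of water should give, ortho-specifically, the 2-phenyl-4H-1,3,2-benzodioxaborin 3,7,8-tris(benzyloxy)-5-[7,8-bis(benzyloxy)-2-phenyl-4H-1,3,2-benzodioxaborin-4-yl]-2-[3,4-bis(benzyloxy)phenyl]-4H-chromen-4-one F8. Transesterification with 2,2-dimethylpropane-1,3-diol at rt under neutral conditions releases 14.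

**Further compounds**
F1 | step 11 | 3,7,8-tris(benzyloxy)-5-[(3R,4S)-3,7,8-tris(benzyloxy)-2-hydroxy-3,4-dihydro-2H-chromen-4-yl]-2-[3,4-bis(benzyloxy)phenyl]-4H-chromen-4-one (anomer mixture) | O=c1c(OCc2ccccc2)c(-c2ccc(OCc3ccccc3)c(OCc3ccccc3)c2)oc2c(OCc3ccccc3)c(OCc3ccccc3)cc([C@H]3c4ccc(OCc5ccccc5)c(OCc5ccccc5)c4OC(O)[C@@H]3OCc3ccccc3)c12
F2 | step 11 | [3,4-bis(benzyloxy)phenyl]magnesium bromide | Br[Mg]c1ccc(OCc2ccccc2)c(OCc2ccccc2)c1
F3 | step 11 | (2R,3S)-2-(benzyloxy)-1-[3,4-bis(benzyloxy)phenyl]-3-[3,4-bis(benzyloxy)-2-hydroxyphenyl]-3-{3,7,8-tris(benzyloxy)-2-[3,4-bis(benzyloxy)phenyl]-4-oxo-4H-chromen-5-yl}propan-1-ol (C1 epimers) | O=c1c(OCc2ccccc2)c(-c2ccc(OCc3ccccc3)c(OCc3ccccc3)c2)oc2c(OCc3ccccc3)c(OCc3ccccc3)cc([C@@H](c4ccc(OCc5ccccc5)c(OCc5ccccc5)c4O)[C@@H](OCc4ccccc4)C(O)c4ccc(OCc5ccccc5)c(OCc5ccccc5)c4)c12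
F4 | step 11 | (2R,3S)-2-(benzyloxy)-1-[3,4-bis(benzyloxy)phenyl]-3-[3,4-bis(benzyloxy)-2-hydroxyphenyl]-3-{3,7,8-tris(benzyloxy)-2-[3,4-bis(benzyloxy)phenyl]-4-oxo-4H-chromen-5-yl}propan-1-one | O=c1c(OCc2ccccc2)c(-c2ccc(OCc3ccccc3)c(OCc3ccccc3)c2)oc2c(OCc3ccccc3)c(OCc3ccccc3)cc([C@@H](c4ccc(OCc5ccccc5)c(OCc5ccccc5)c4O)[C@@H](OCc4ccccc4)C(=O)c4ccc(OCc5ccccc5)c(OCc5ccccc5)c4)c12
F5 | step 11 | 3,7,8-tris(benzyloxy)-5-{(2R,3R,4S)-3,7,8-tris(benzyloxy)-2-[3,4-bis(benzyloxy)phenyl]-3,4-dihydro-2H-chromen-4-yl}-2-[3,4-bis(benzyloxy)phenyl]-4H-chromen-4-one | O=c1c(OCc2ccccc2)c(-c2ccc(OCc3ccccc3)c(OCc3ccccc3)c2)oc2c(OCc3ccccc3)c(OCc3ccccc3)cc([C@H]3c4ccc(OCc5ccccc5)c(OCc5ccccc5)c4O[C@H](c4ccc(OCc5ccccc5)c(OCc5ccccc5)c4)[C@@H]3OCc3ccccc3)c12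
F6 | step 12 | 2-{(Z)-2-[3,4-bis(benzyloxy)phenyl]ethenyl}-4,4,5,5-tetramethyl-1,3,2-dioxaborolane | CC1(C)OB(/C=C\c2ccc(OCc3ccccc3)c(OCc3ccccc3)c2)OC1(C)C
F7 | step 12 | 3,7,8-tris(benzyloxy)-5-{(2S,3R,4S)-7,8-bis(benzyloxy)-2-[3,4-bis(benzyloxy)phenyl]-3-(4,4,5,5-tetramethyl-1,3,2-dioxaborolan-2-yl)-3,4-dihydro-2H-chromen-4-yl}-2-[3,4-bis(benzyloxy)phenyl]-4H-chromen-4-one (2,3-cis, 3,4-trans) | O=c1c(OCc2ccccc2)c(-c2ccc(OCc3ccccc3)c(OCc3ccccc3)c2)oc2c(OCc3ccccc3)c(OCc3ccccc3)cc([C@H]3c4ccc(OCc5ccccc5)c(OCc5ccccc5)c4O[C@H](c4ccc(OCc5ccccc5)c(OCc5ccccc5)c4)[C@@H]3B3OC(C)(C)C(C)(C)O3)c12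
F8 | step 8 | rac-3,7,8-tris(benzyloxy)-5-[7,8-bis(benzyloxy)-2-phenyl-4H-1,3,2-benzodioxaborin-4-yl]-2-[3,4-bis(benzyloxy)phenyl]-4H-chromen-4-one | O=c1c(OCc2ccccc2)c(-c2ccc(OCc3ccccc3)c(OCc3ccccc3)c2)oc2c(OCc3ccccc3)c(OCc3ccccc3)cc(C3OB(c4ccccc4)Oc4c(OCc5ccccc5)c(OCc5ccccc5)ccc43)c12
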